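(The readings were generated by integration for an exercise.)

Divide the Ptn charged by the Sub charged before reading any curve; I did that for the three new flasks, which differ in Bse.

| flask | Sub | Bse | Ptn | remark | time |
|---|---|---|---|---|---|
| oak | 30 mM | 24 mM | 16 mM | run made earlier |  |
| grey | 20 mM | 41.0 mM | 16.0 mM |  | 10 d |
| teal | 20 mM | 24.0 mM | 16.0 mM |  | 10 d |
| green | 20 mM | 31.0 mM | 16.0 mM |  | 10 d |

- oak (time / d: Sub / %, Tgt / %): 0.333: 84.7, 12.0; 0.833: 64.1, 31.9; 1.67: 36.2, 47.4; 2.50: 21.4, 51.8; 4.00: 15.2, 52.8; 5.00: 14.4, 53.1; 6.00: 13.5, 52.9

(each reading ± 0.5 percentage points)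

- given per volume of solution although it is solid: Sub
- reactions considered so far: Sub2 + Ptn2 -> Bpr + Tgt; Ptn2 + Bpr <-> Ptn; Bpr + Bse <-> Bpr.Bse; Sub <-> Sub2
- at the start none of Sub is in solution
- what has only dissolved of Sub counts as not reacted
- no earlier run changes the charge of Bse; that part of a forecast is a guess

* part of the Sub that has reacted (what has only dissolved counts as not reacted) at the end, grey
* part of the Sub that has reacted (what has only dissolved counts as not reacted) at the end, teal
* part of the Sub that has reacted (what has only dissolved counts as not reacted) at the end, green
* what raising the concentration of Bse from its lowest to its highest value here does to the part of the Sub that has reacted (what has only dissolved counts as not reacted) (changes below 5 percentage points count as none) (it rises / no change / it falls)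

I began with the main step alone, Sub2 + Ptn2 -> Bpr + Tgt. Each Tgt takes one Ptn2 and each Ptn2 comes out of one Ptn, which made Ptn the limiting reagent:

C = 16.0 mM / 20 mM = 80.0%

I called C, Ptn charged over Sub charged, the ceiling on Tgt as a part of the Sub charged. For oak the same division gave 53.3%, and its Tgt reading was 53.1% at 5.00 d.

Next I added the release of Ptn2 from Ptn and the binding of Bpr by Bse. Each Ptn used gives two Bpr, so the ceiling means:

Bpr released = 32.0 mM

Teal's 24.0 mM of Bse falls short of this, leaving 8.00 mM unbound by this count, but oak had the same Bse and Ptn charges and its Tgt readings still stood within their scatter of its ceiling. Extra Bse was a guess, yet I expected it to free Ptn2 without raising C.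

Last I added dissolving. Taking oak's Sub column as the undissolved solid, its final readings left about 10.1 mM dissolved and unreacted, and the 4.00 mM beyond the ceiling in the new flasks is less, so I expected no solid to remain in them. Oak's Tgt readings were flat within their scatter from 4.00 d, well inside 10 d, though I accepted a slower last stretch at lower Sub2. My number stayed at 80.0% for each flask.

The forecast was lower for two of them: 80% for grey, 79% for teal, 79.5% for green, with no change as the trend, on the ground that “The yield is therefore capped 1:1 by Ptn”.

Grey gave 80.0%, teal 80.0% and green 80.0%, a change of 0 percentage points, so the trend was no change.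

    Sub2 + Ptn2 → Bpr + Tgt (k = 0.0140 /M/s)
    Ptn2 + Bpr ⇌ Ptn, settled at all times (K = 570 /M)
    Bpr + Bse ⇌ Bpr.Bse, settled at all times (K = 2.40 × 10⁵ /M)
    Sub ⇌ Sub2, rate k4*(cs4 - [Sub2]) while solid is left; crystals form when [Sub2] > cs4 (solubility = 9.90 mM, k = 1.70 × 10⁻⁵ /s)

Teal stopped at 80.0% through the using up of Ptn: at 10.0 d it held 0% of its Ptn, and the same run without that using up gave 100%. C does not show the free Bse, 0.0520% of the charge in teal against 22.0% in grey, but the difference in Bse is not the reason for grey's figure.

For a neighbour of grey charged with 4.0 mM of Ptn, the same division gives 20.0%, and that flask gave 20.0%.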